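**Retrosynthetic overview**
1. 9 ⇒ trans-oxirane 5 + (2S)-pinocembrin 6. The C8–O aryl ether is made last, with retention at the benzylic carbon (aryloxide delivered from boron), so the trans-epoxide gives the threo 7-OH/8-OAr pair directly.
2. 5 ⇒ (S)-goniothalamin 4 by reagent-controlled epoxidation of the styryl alkene (lactone first, oxirane second, as in the plant).
3. 4 ⇒ cinnamaldehyde 1 + methyl but-3-enoate 2. One step: acetate-type chain extension (vinylogous aldol) and chain-release lactonisation of the Z-δ-hydroxy enoate, which sets C6.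
4. Ring order: dihydropyranone → oxirane → oxirane opened by the flavanone 7-OH. The flavanone ring is not built; it arrives as natural (2S)-pinocembrin, the chalcone-cyclisation product, so C2 is never exposed to a late, unselective ring closure.

Assumption: natural (2S)-pinocembrin and the L-fructose-derived (ent) Shi ketone are bought.

**Step 1**
Reactants: 1 (E)-cinnamaldehyde; 2 methyl but-3-enoate
Product: 4 (S)-goniothalamin, via hydroxy dienoate 3 (not isolated)
Conditions: Cu(MeCN)4PF6 (5 mol%), DTBM-SEGPHOS (6 mol%, antipode giving the 6S lactone), Barton's base (10 mol%), 2 (2 equiv), THF, −20 °C → rt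
Reagents that add atoms: none
Why: Copper(I)-catalysed direct asymmetric vinylogous aldol reaction with in-situ lactonisation: the soft-enolised copper dienolate of 2 attacks the aldehyde through its γ-carbon in a closed transition state that gives the Z-enoate, the bisphosphine selects the aldehyde face (C6 = S), and the copper alkoxide of 3 closes irreversibly onto the ester, releasing methoxide as the turnover base.

**Step 2**
Reactants: 4 (S)-goniothalamin
Product: 5 (6S)-6-[(2S,3S)-3-phenyloxiran-2-yl]-5,6-dihydro-2H-pyran-2-one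
Conditions: ent-Shi ketone (0.3 equiv), Oxone, K2CO3, Bu4NHSO4, MeCN–DMM/aq. Na2B4O7–Na2EDTA (pH ≈ 10), 0 °C, 2 h
Reagents that add atoms: Oxone (potassium peroxymonosulfate, KHSO5), [K+].[O-]S(=O)(=O)OO
Why: Shi asymmetric epoxidation: the electrophilic chiral dioxirane reacts only with the electron-rich styryl alkene (not the enoate), and the spiro transition state of the L-series ketone gives the (7S,8S) trans-oxirane (the D-series ketone gives R,R on trans-β-alkylstyrenes), overriding the weak bias of C6.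

**Step 3**
Reactants: 5 (6S)-6-[(2S,3S)-3-phenyloxiran-2-yl]-5,6-dihydro-2H-pyran-2-one; 6 (2S)-pinocembrin
Product: 9 CNP0113500.1, via tris(aryl) borate 7 (not isolated), via borate ester 8 (not isolated)
Conditions: 6 (3.0 equiv), B(OH)3 (1.0 equiv), PhMe, Dean–Stark, reflux, 3 h; cool, add 5 (1.0 equiv) in CH2Cl2, 0 °C → rt; pH 7 phosphate buffer work-up (unused 6 recovered)
Reagents that add atoms: boric acid, OB(O)O (its boron is carried only in 7 and 8)
Why: Proposed new method: the Lewis-acidic triaryl borate 7 binds the oxirane oxygen, the benzylic C8–O bond ionises to a tight ion pair, and an aryloxide is passed from boron to C8 on the face the oxygen has just left (SNi, five-membered B–O7–C7–C8–OAr transition state that keeps phenyl and lactone trans), so C8 is formed with retention (8S) while C6 and C7 are untouched, giving threo borate ester 8, which hydrolyses to 9 on work-up; only the acidic, non-hydrogen-bonded 7-OH of 6 is bound to boron and the flavanone C2 centre never sees base; closest known reaction type: syn-stereoselective ring opening of aryl epoxides with triaryl borates (internal-return solvolysis of aryl oxiranes).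

**Compound list**
1 | (E)-cinnamaldehyde | O=C/C=C/c1ccccc1 | starting material
2 | methyl but-3-enoate | COC(=O)CC=C | starting material
3 | methyl (2Z,5S,6E)-5-hydroxy-7-phenylhepta-2,6-dienoate (formed as its copper(I) alkoxide) | COC(=O)/C=C\C[C@H](O)/C=C/c1ccccc1 | intermediate
4 | (S)-goniothalamin, (6S)-6-[(E)-2-phenylethenyl]-5,6-dihydro-2H-pyran-2-one | O=C1C=CC[C@@H](/C=C/c2ccccc2)O1 | intermediate
5 | (6S)-6-[(2S,3S)-3-phenyloxiran-2-yl]-5,6-dihydro-2H-pyran-2-one | O=C1C=CC[C@@H]([C@@H]2O[C@H]2c2ccccc2)O1 | intermediate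
6 | (2S)-pinocembrin, (2S)-5,7-dihydroxy-2-phenyl-2,3-dihydro-4H-chromen-4-one | Oc1cc(O)c2c(c1)O[C@H](c1ccccc1)CC2=O | starting material
7 | tris[(2S)-5-hydroxy-4-oxo-2-phenyl-3,4-dihydro-2H-chromen-7-yl] borate | B(Oc1cc(O)c2c(c1)O[C@H](c1ccccc1)CC2=O)(Oc1cc(O)c2c(c1)O[C@H](c1ccccc1)CC2=O)Oc1cc(O)c2c(c1)O[C@H](c1ccccc1)CC2=O | intermediate
8 | bis[(2S)-5-hydroxy-4-oxo-2-phenylchroman-7-yl] borate ester of 9 at the C7 oxygen (threo, 6S,7S,8S) | O=C1C=CC[C@@H]([C@H](OB(Oc2cc(O)c3c(c2)O[C@H](c2ccccc2)CC3=O)Oc2cc(O)c3c(c2)O[C@H](c2ccccc2)CC3=O)[C@@H](Oc2cc(O)c3c(c2)O[C@H](c2ccccc2)CC3=O)c2ccccc2)O1 | intermediate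
9 | CNP0113500.1, (6S)-6-[(1S,2S)-1-hydroxy-2-{[(2S)-5-hydroxy-4-oxo-2-phenyl-3,4-dihydro-2H-chromen-7-yl]oxy}-2-phenylethyl]-5,6-dihydro-2H-pyran-2-one | O=C1C=CC[C@@H]([C@H](O)[C@@H](Oc2cc(O)c3c(c2)O[C@H](c2ccccc2)CC3=O)c2ccccc2)O1 | target

**Step count and risks**
Total steps: 3. Longest linear sequence: 3 (1 → 4 → 5 → 9).

Most at risk is step 3. The borate may bind the 5-OH/C4=O chelate site of pinocembrin and lose Lewis acidity. The benzylic cation may be trapped at C6/C8 of the flavanone (C-alkylation) or undergo a Meinwald shift. Retention may be incomplete for an acyclic trans-epoxide. The fallback sets out from 4 and returns at 9, and replaces retention at C8 by two clean inversions. Epoxidise 4 with the D-fructose-derived Shi ketone to (6S)-6-[(2R,3R)-3-phenyloxiran-2-yl]-5,6-dihydro-2H-pyran-2-one F5. Open it at the benzylic carbon with the caesium 7-phenoxide of 6 (Cs2CO3 0.3 equiv, DMF, 40 °C, SN2 with inversion at C8) to the erythro C7-epimer of the target, (6S)-6-[(1R,2S)-1-hydroxy-2-{[(2S)-5-hydroxy-4-oxo-2-phenyl-3,4-dihydro-2H-chromen-7-yl]oxy}-2-phenylethyl]-5,6-dihydro-2H-pyran-2-one F6. Invert C7 by Mitsunobu esterification (ClCH2CO2H, PPh3, DIAD, PhMe) to (1S,2S)-2-{[(2S)-5-hydroxy-4-oxo-2-phenyl-3,4-dihydro-2H-chromen-7-yl]oxy}-1-[(2S)-6-oxo-3,6-dihydro-2H-pyran-2-yl]-2-phenylethyl chloroacetate F7. Remove the chloroacetyl group with thiourea/NaHCO3 in EtOH to give 9.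

Second is step 1. Soft enolisation of a simple methyl ester may be slow, α-aldol or isomerisation of 2 to the crotonate may compete, and the level of induction on an enal is not guaranteed. The fallback sets out from 1 and returns at 4, and builds the lactone by metathesis instead of aldol–lactonisation. Keck allylation of 1 ((S)-BINOL/Ti(OiPr)4, allyltributylstannane) gives (3S,1E)-1-phenylhexa-1,5-dien-3-ol F1. Acryloyl chloride/Et3N gives (3S,1E)-1-phenylhexa-1,5-dien-3-yl prop-2-enoate F2. Ring-closing metathesis (Grubbs II, CH2Cl2, 40 °C) then gives 4.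

Third is step 2. The unsaturated δ-lactone may hydrolyse at the pH the catalytic Shi cycle needs, and the reagent must override the substrate's preference for the other epoxide. The fallback sets out from 1 (with 2) and returns at 5, and makes the oxirane before the lactone. Organocatalytic epoxidation of 1 (H2O2, (R)-diarylprolinol TMS ether, CH2Cl2) gives (2R,3S)-3-phenyloxirane-2-carbaldehyde F3. The step-1 copper-catalysed vinylogous aldol–lactonisation with 2 is then run on this aldehyde. It passes through methyl (2Z,5S)-5-hydroxy-5-[(2S,3S)-3-phenyloxiran-2-yl]pent-2-enoate F4 (not isolated), which lactonises to 5, with the appropriate ligand enantiomer fixing C6.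

**Further compounds**
F1 | step 1 | (3S,1E)-1-phenylhexa-1,5-dien-3-ol | C=CC[C@H](O)/C=C/c1ccccc1
F2 | step 1 | (3S,1E)-1-phenylhexa-1,5-dien-3-yl prop-2-enoate | C=CC[C@H](OC(=O)C=C)/C=C/c1ccccc1
F3 | step 2 | (2R,3S)-3-phenyloxirane-2-carbaldehyde | O=C[C@@H]1O[C@H]1c1ccccc1
F4 | step 2 | methyl (2Z,5S)-5-hydroxy-5-[(2S,3S)-3-phenyloxiran-2-yl]pent-2-enoate | COC(=O)/C=C\C[C@H](O)[C@@H]1O[C@H]1c1ccccc1
F5 | step 3 | (6S)-6-[(2R,3R)-3-phenyloxiran-2-yl]-5,6-dihydro-2H-pyran-2-one | O=C1C=CC[C@@H]([C@H]2O[C@@H]2c2ccccc2)O1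
F6 | step 3 | (6S)-6-[(1R,2S)-1-hydroxy-2-{[(2S)-5-hydroxy-4-oxo-2-phenyl-3,4-dihydro-2H-chromen-7-yl]oxy}-2-phenylethyl]-5,6-dihydro-2H-pyran-2-one | O=C1C=CC[C@@H]([C@@H](O)[C@@H](Oc2cc(O)c3c(c2)O[C@H](c2ccccc2)CC3=O)c2ccccc2)O1
F7 | step 3 | (1S,2S)-2-{[(2S)-5-hydroxy-4-oxo-2-phenyl-3,4-dihydro-2H-chromen-7-yl]oxy}-1-[(2S)-6-oxo-3,6-dihydro-2H-pyran-2-yl]-2-phenylethyl chloroacetate | O=C1C=CC[C@@H]([C@H](OC(=O)CCl)[C@@H](Oc2cc(O)c3c(c2)O[C@H](c2ccccc2)CC3=O)c2ccccc2)O1
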